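**Retrosynthetic overview**
- Target 16 is a diaryl ether whose oxygen joins ring A C2 (between C1–CO2H and C3–CHO) to ring B C5 (between C4–OH and C6–CH3). Both carbons are flanked on both sides, so this C–O–C link is made as an alkyl C–O bond and ring B is built around it.
- Endgame: 16 from 15 by BCl3 debenzylation; 15 from 14 by Rieche formylation of ring A C3, the last free aromatic C–H of the core.
- Ring B of 14 comes from cyclohexanedione 12 by aromatisation. 12 is cut by a (3+3) Michael–Dieckmann annulation into dimethyl malonate 10 (ring B C1, C2) and 4-aryloxyhex-4-en-3-one 9 (ring B C3 to C6).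
- Enone 9 comes from ring A phenol 4 and trans-4,5-epoxyhexan-3-one 6 (epoxide opening, then dehydration). Phenol 4 comes from orcylaldehyde 1 by chlorite oxidation with ring chlorination, then benzylation.
- Ring order: ring A is bought as an arene and only decorated; ring B is the only ring formed (step 6) and is aromatised in step 7.

Key step: step 6

Assumption: the target has no stereocentre, so intermediates 6, 7, 8, 11, 12 and 13 are carried as racemates or diastereomer mixtures; a SMILES with descriptors shows one enantiomer of a racemate.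

**Step 1**
Reactants: 1 2,4-dihydroxy-6-methylbenzaldehyde (orcylaldehyde)
Product: 3 3-chloro-4,6-dihydroxy-2-methylbenzoic acid (5-chloroorsellinic acid), via orsellinic acid 2 (not isolated)
Conditions: NaClO2 (1.2 equiv), NaH2PO4, THF/H2O, 0 °C to rt, no hypochlorite scavenger
Reagents that add atoms: sodium chlorite NaClO2, [Na+].[O-]Cl=O
Why: Lindgren–Pinnick chlorite oxidation turns the aldehyde into the acid and releases one equivalent of HOCl, which, with no scavenger present, should chlorinate the activated resorcinol ring next to the methyl group (ortho to the 4-hydroxyl), the usual site for such resorcylates.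

**Step 2**
Reactants: 3 5-chloroorsellinic acid
Product: 4 benzyl 4-(benzyloxy)-3-chloro-6-hydroxy-2-methylbenzoate (ring A phenol)
Conditions: BnBr (2.1 equiv), K2CO3 (2.2 equiv), DMF, rt
Reagents that add atoms: benzyl bromide, BrCc1ccccc1
Why: Carboxylate alkylation and Williamson etherification take the acid and the unchelated 4-hydroxyl, while the 6-hydroxyl, hydrogen-bonded to the ester carbonyl, should stay free under carbonate conditions.

**Step 3**
Reactants: 5 (E)-hex-4-en-3-one
Product: 6 trans-4,5-epoxyhexan-3-one (racemic)
Conditions: 30% H2O2, NaOH (cat.), MeOH, 0 °C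
Reagents that add atoms: hydrogen peroxide, OO
Why: Weitz–Scheffer nucleophilic epoxidation (conjugate addition of hydroperoxide, then closure from the enolate) should give the trans epoxide from the E enone, as a racemate because no chiral element is present.

**Step 4**
Reactants: 4 ring A phenol; 6 trans-4,5-epoxyhexan-3-one (1.5 equiv)
Product: 7 benzyl 4-(benzyloxy)-3-chloro-6-[(2-hydroxy-4-oxohexan-3-yl)oxy]-2-methylbenzoate (racemic)
Conditions: Cs2CO3 (0.2 equiv), DMF, 50 °C
Reagents that add atoms: none
Why: Base-catalysed opening of an alpha,beta-epoxy ketone by a phenoxide at the carbonyl-activated alpha carbon, as known for epoxy ketones with phenols and thiols, should form the alkyl C–O bond; the new centre arises by SN2 inversion (the carbinol centre keeps its configuration) and is of no consequence.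

**Step 5**
Reactants: 7 beta-hydroxy alpha-aryloxy ketone
Product: 9 benzyl 4-(benzyloxy)-3-chloro-2-methyl-6-{[(2Z)-4-oxohex-2-en-3-yl]oxy}benzoate (4-aryloxyhex-4-en-3-one), via methanesulfonate 8 (not isolated)
Conditions: MsCl, Et3N (3 equiv), CH2Cl2, 0 °C to rt
Reagents that add atoms: none
Why: Mesylation of the aldol hydroxyl and E1cB elimination by triethylamine (aldol dehydration) should give the conjugated alpha-aryloxy enone; both stereocentres are erased and the alkene geometry (Z expected) does not matter.

**Step 6**
Reactants: 9 4-aryloxyhex-4-en-3-one; 10 dimethyl malonate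
Product: 12 methyl 5-aryloxy-3,6-dimethyl-2,4-dioxocyclohexane-1-carboxylate (aryl = ring A; diastereomer and enol mixture), via Michael adduct 11 (not isolated)
Conditions: NaH (1.05 equiv), THF, 0 °C; add 9, rt to 65 °C; then 1 M HCl
Reagents that add atoms: none
Why: Proposed new method: sodium dimethyl malonate adds 1,4 to the methyl-bearing beta carbon of enone 9, the alpha-aryloxy enolate so formed passes its charge by proton transfer to the ethyl-side alpha carbon, and that carbon acylates on one malonate ester with loss of methoxide, which is consumed at once by deprotonating the acidic 1,3-dione, so that every reversible stage drains into one stabilised enolate. The closest known reaction type is the malonate/enone Michael–Dieckmann annulation that gives dimedone and, from hex-4-en-3-one itself, methyl 3,6-dimethyl-2,4-dioxocyclohexanecarboxylate; new here is the aryloxy group on the enone alpha carbon. The carbocycle of ring B is closed by a 6-exo-trig Dieckmann (Claisen) acylation forming C2–C3, after the intermolecular Michael bond C1–C6. The four new stereocentres (C1, C3, C5, C6) are not controlled, equilibrate through enol forms and are all removed in step 7. The step needs conjugate rather than carbonyl addition, closure through the ethyl-side carbon, retention of the aryloxy group and an intact ring A ester: the ethyl group is the only other enolisable arm so only one six-membered closure exists, aryloxide is a poor leaving group for cyclopropane closure, and the fully substituted C5 carbanion could reach the di-ortho-substituted benzyl ester only to give a non-enolisable benzofuranone that reverts. One equivalent of the non-nucleophilic base NaH keeps free alkoxide low and so guards the hindered benzyl ester against exchange.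

**Step 7**
Reactants: 12 aryloxy cyclohexanedione
Product: 14 methyl 5-[5-(benzyloxy)-2-(benzyloxycarbonyl)-4-chloro-3-methylphenoxy]-2,4-dihydroxy-3,6-dimethylbenzoate (protected diaryl ether), via 3-bromo-2,4-dione 13 (not isolated)
Conditions: NBS (1.0 equiv), DMF, 0 °C; then LiBr (0.2 equiv), 60 °C
Reagents that add atoms: none
Why: The enolised 1,3-dione should be brominated at C3 by one equivalent of NBS; bromide-mediated transfer of the halogen to an enolisable ring carbon (C1 or C5) and loss of HBr then give a cyclohexadienone that tautomerises to the resorcinol. This halogenation–dehydrohalogenation is known for 3-alkyl dihydro-beta-resorcylates, no base is used so Favorskii contraction is avoided, and ring B has no free position for further bromination.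

**Step 8**
Reactants: 14 protected diaryl ether
Product: 15 methyl 5-[3-(benzyloxy)-6-(benzyloxycarbonyl)-4-chloro-2-formyl-5-methylphenoxy]-2,4-dihydroxy-3,6-dimethylbenzoate
Conditions: Cl2CHOMe (3 equiv), TiCl4 (5 equiv), CH2Cl2, -78 to 0 °C; then aq. HCl
Reagents that add atoms: dichloromethyl methyl ether, COC(Cl)Cl; water, O
Why: Rieche formylation should occur at ring A C3, which is ortho to two ether oxygens, para to the methyl group and the only unsubstituted carbon of either core ring (the benzyl phenyl rings are unactivated), with the TiCl4-bound ether oxygens directing the electrophile.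

**Step 9**
Reactants: 15 formylated protected diaryl ether
Product: 16 5-chloro-2-[2,4-dihydroxy-5-(methoxycarbonyl)-3,6-dimethylphenoxy]-3-formyl-4-hydroxy-6-methylbenzoic acid (target)
Conditions: BCl3 (5 equiv), CH2Cl2, -78 to 0 °C; then H2O
Reagents that add atoms: none
Why: BCl3 cleaves the benzyl aryl ether (assisted by chelation to the ortho formyl group) and the benzyl ester by chloride attack at the benzylic carbon, and at low temperature should spare the methyl ester, diaryl ether, aryl chloride and aldehyde, which hydrogenolysis would endanger.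

**Compound list**
1 | 2,4-dihydroxy-6-methylbenzaldehyde (orcylaldehyde) | Cc1cc(O)cc(O)c1C=O | starting material
2 | 2,4-dihydroxy-6-methylbenzoic acid (orsellinic acid) | Cc1cc(O)cc(O)c1C(=O)O | intermediate
3 | 3-chloro-4,6-dihydroxy-2-methylbenzoic acid | Cc1c(Cl)c(O)cc(O)c1C(=O)O | intermediate
4 | benzyl 4-(benzyloxy)-3-chloro-6-hydroxy-2-methylbenzoate | Cc1c(Cl)c(OCc2ccccc2)cc(O)c1C(=O)OCc1ccccc1 | intermediate
5 | (E)-hex-4-en-3-one | C/C=C/C(=O)CC | starting material
6 | trans-4,5-epoxyhexan-3-one (racemic, (4S,5R) drawn) | C[C@H]1O[C@@H]1C(=O)CC | intermediate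
7 | benzyl 4-(benzyloxy)-3-chloro-6-[(2-hydroxy-4-oxohexan-3-yl)oxy]-2-methylbenzoate (racemic, one enantiomer drawn) | C[C@@H](O)[C@@H](Oc1cc(OCc2ccccc2)c(Cl)c(C)c1C(=O)OCc1ccccc1)C(=O)CC | intermediate
8 | methanesulfonate of 7 (racemic, one enantiomer drawn) | C[C@@H](OS(C)(=O)=O)[C@@H](Oc1cc(OCc2ccccc2)c(Cl)c(C)c1C(=O)OCc1ccccc1)C(=O)CC | intermediate
9 | benzyl 4-(benzyloxy)-3-chloro-2-methyl-6-{[(2Z)-4-oxohex-2-en-3-yl]oxy}benzoate | C/C=C(\Oc1cc(OCc2ccccc2)c(Cl)c(C)c1C(=O)OCc1ccccc1)C(=O)CC | intermediate
10 | dimethyl malonate | COC(=O)CC(=O)OC | starting material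
11 | dimethyl 2-(3-aryloxy-4-oxohexan-2-yl)malonate, aryl = ring A (diastereomer mixture) | COC(=O)C(C(=O)OC)C(C)C(Oc1cc(OCc2ccccc2)c(Cl)c(C)c1C(=O)OCc1ccccc1)C(=O)CC | intermediate
12 | methyl 5-[5-(benzyloxy)-2-(benzyloxycarbonyl)-4-chloro-3-methylphenoxy]-3,6-dimethyl-2,4-dioxocyclohexane-1-carboxylate (diastereomer and enol mixture) | COC(=O)C1C(C)C(Oc2cc(OCc3ccccc3)c(Cl)c(C)c2C(=O)OCc2ccccc2)C(=O)C(C)C1=O | intermediate
13 | 3-bromo derivative of 12 (diastereomer mixture) | COC(=O)C1C(C)C(Oc2cc(OCc3ccccc3)c(Cl)c(C)c2C(=O)OCc2ccccc2)C(=O)C(C)(Br)C1=O | intermediate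
14 | methyl 5-[5-(benzyloxy)-2-(benzyloxycarbonyl)-4-chloro-3-methylphenoxy]-2,4-dihydroxy-3,6-dimethylbenzoate | COC(=O)c1c(C)c(Oc2cc(OCc3ccccc3)c(Cl)c(C)c2C(=O)OCc2ccccc2)c(O)c(C)c1O | intermediate
15 | methyl 5-[3-(benzyloxy)-6-(benzyloxycarbonyl)-4-chloro-2-formyl-5-methylphenoxy]-2,4-dihydroxy-3,6-dimethylbenzoate | COC(=O)c1c(C)c(Oc2c(C=O)c(OCc3ccccc3)c(Cl)c(C)c2C(=O)OCc2ccccc2)c(O)c(C)c1O | intermediate
16 | 5-chloro-2-[2,4-dihydroxy-5-(methoxycarbonyl)-3,6-dimethylphenoxy]-3-formyl-4-hydroxy-6-methylbenzoic acid | COC(=O)c1c(C)c(Oc2c(C=O)c(O)c(Cl)c(C)c2C(=O)O)c(O)c(C)c1O | target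

**Step count**
Total steps: 9. Longest linear sequence: 8 (steps 1, 2, 4, 5, 6, 7, 8, 9); step 3 is a one-step side branch.

**Steps most likely to fail**

Step 6. The conjugate addition may stall or reverse because the alpha-aryloxy group makes the enone a poorer acceptor, or the adduct may shed aryloxide before the ring closes. The fallback sets out from phenol 4 and returns at 14 by a known copper-catalysed Ullmann-type etherification, accepting the crowding at ring B C5. Commercial methyl 2,4-dihydroxy-3,6-dimethylbenzoate would be iodinated at its only free ring position (NIS, MeCN) to methyl 2,4-dihydroxy-5-iodo-3,6-dimethylbenzoate F1. Both hydroxyls would be capped (NaH, MOMCl, DMF) to give methyl 5-iodo-2,4-bis(methoxymethoxy)-3,6-dimethylbenzoate F2. F2 and 4 would be coupled (CuI, a salt of monovalent copper, picolinic acid, K3PO4, DMSO, 90 °C) to methyl 5-[5-(benzyloxy)-2-(benzyloxycarbonyl)-4-chloro-3-methylphenoxy]-2,4-bis(methoxymethoxy)-3,6-dimethylbenzoate F3. Mild acid (HCl, MeOH/THF, rt) would remove the acetals and give 14.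

Step 4. The phenoxide may attack the beta carbon of the epoxide instead of the alpha carbon, or the hydroxy ketone may undergo retro-aldol cleavage under base. The fallback sets out from phenol 4 and returns at enone 9, replacing steps 3 to 5 by carbenoid O–H insertion and olefination. Commercial diethyl (2-oxobutyl)phosphonate would undergo diazo transfer (4-acetamidobenzenesulfonyl azide, Et3N, MeCN) to diethyl (1-diazo-2-oxobutyl)phosphonate F4. Rh2(OAc)4-catalysed O–H insertion into 4 (toluene, 80 °C) would give benzyl 4-(benzyloxy)-3-chloro-6-{[1-(diethoxyphosphoryl)-2-oxobutyl]oxy}-2-methylbenzoate F5. Horner–Wadsworth–Emmons reaction of F5 with acetaldehyde (LiCl, DBU, MeCN, 0 °C) would give 9.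

Step 7. Transfer of the halogen away from the blocked C3 may be slow, leaving room for ring contraction or for attack of the liberated HBr on the benzyl groups. The fallback sets out from 12 and returns at 14 in one operation by quinone dehydrogenation (DDQ, 1.1 equiv, dioxane, 80 °C). It removes hydride directly from the dienol and uses no halogen or acid; it makes no compound outside the list (F0).

**Further compounds**
F1 | step 6 | methyl 2,4-dihydroxy-5-iodo-3,6-dimethylbenzoate | COC(=O)c1c(C)c(I)c(O)c(C)c1O
F2 | step 6 | methyl 5-iodo-2,4-bis(methoxymethoxy)-3,6-dimethylbenzoate | COC(=O)c1c(C)c(I)c(OCOC)c(C)c1OCOC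
F3 | step 6 | methyl 5-[5-(benzyloxy)-2-(benzyloxycarbonyl)-4-chloro-3-methylphenoxy]-2,4-bis(methoxymethoxy)-3,6-dimethylbenzoate | COC(=O)c1c(C)c(Oc2cc(OCc3ccccc3)c(Cl)c(C)c2C(=O)OCc2ccccc2)c(OCOC)c(C)c1OCOC
F4 | step 4 | diethyl (1-diazo-2-oxobutyl)phosphonate | CCC(=O)C(=[N+]=[N-])P(=O)(OCC)OCC
F5 | step 4 | benzyl 4-(benzyloxy)-3-chloro-6-{[1-(diethoxyphosphoryl)-2-oxobutyl]oxy}-2-methylbenzoate | CCC(=O)C(Oc1cc(OCc2ccccc2)c(Cl)c(C)c1C(=O)OCc1ccccc1)P(=O)(OCC)OCC
F0 | step 7 | none | none
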